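**Plan**

1. Cuts, last to first: the oxetane O–C-5′ bond; the enol-ether O–C-3′ and tetrahydropyran O–C-6′ bonds (both made by opening epoxides); C-11–C-1′. This leaves a dibenzo[b,f]oxepin-10(11H)-one and a bis-epoxy iodide. The oxepinone is cut across the seven-membered ring at the aryl–O bond on ring A and at C-10–C-11, giving two benzene esters.
2. Forward: rings A and B are bought as benzenes. The oxepine closes first (step 6), the side chain is joined (step 14), the 4H-pyran and tetrahydropyran close together (step 15), and the oxetane closes last (step 16).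
3. Feature used in step 6: ring B carries the ether oxygen and C-10 on neighbouring carbons (a salicylate, since the enol-ether carbon C-10 is a masked ketone). Ring A carries the ether carbon and C-11 on neighbouring carbons, and C-11 is the α-carbon of that masked ketone. A CO2Me helper on C-11 makes it a nucleophile and is removed in step 7.
4. Stereochemistry: C-5′ comes from a ligand-controlled vinylogous aldol. C-2′ and C-3′ come from Sharpless epoxidation of a (Z)-allylic alcohol, with C-3′ inverted when the ketone oxygen opens the epoxide. C-6′ comes from a hydroxyl-directed epoxidation and is inverted on tetrahydropyran closure. C-5′ is inverted on oxetane closure.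
5. Locants: dibenzo[b,f]oxepine numbers for the tricycle (ring A is the prenylated ring and carries C-11; ring B carries C-10). Side chain runs C-1′ (CH2 on C-11) to C-7′ (CMe2), with CH3 on C-3′.

Key step: step 6

Assumption: in step 9 one enantiomer of the Tol-BINAP copper fluoride catalyst is taken to give the (6R)-lactone; which one does so is to be established on the first run.

**Route**

Step 1
Reactants: 1 2-(2-bromo-4-methoxyphenyl)acetic acid
Product: 3 methyl 2-(2-bromo-4-hydroxyphenyl)acetate, via phenol acid 2 (not isolated)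
Conditions: BBr3, CH2Cl2, −78 to 25 °C; then MeOH, 65 °C
Reagents that add atoms: methanol, CO
Why: BBr3 cleaves the aryl methyl ether (Lewis-acid demethylation) and the methanol quench esterifies the acid in the HBr that forms (Fischer esterification).

Step 2
Reactants: 3 methyl 2-(2-bromo-4-hydroxyphenyl)acetate
Product: 4 methyl 2-(2-bromo-4-hydroxy-5-iodophenyl)acetate
Conditions: N-iodosuccinimide, TsOH (10 mol%), MeCN, 0 to 25 °C
Reagents that add atoms: N-iodosuccinimide, O=C1CCC(=O)N1I
Why: Electrophilic aromatic iodination should go ortho to the phenol at C-5, because the para position is blocked and the other ortho position lies between OH and Br.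

Step 3
Reactants: 4 methyl 2-(2-bromo-4-hydroxy-5-iodophenyl)acetate
Product: 5 methyl 2-[2-bromo-4-hydroxy-5-(3-methylbut-2-en-1-yl)phenyl]acetate
Conditions: Bu3SnCH2CH=CMe2, Pd(PPh3)4 (5 mol%), DMF, 80 °C
Reagents that add atoms: tributyl(3-methylbut-2-en-1-yl)stannane, CCCC[Sn](CCCC)(CCCC)CC=C(C)C
Why: Stille coupling should take place only at the C–I bond, since oxidative addition to an aryl iodide is much faster than to an aryl bromide, and it places the prenyl group ortho to the phenol.

Step 4
Reactants: 5 methyl 2-[2-bromo-4-hydroxy-5-(3-methylbut-2-en-1-yl)phenyl]acetate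
Product: 6 methyl 2-[2-bromo-5-(3-methylbut-2-en-1-yl)-4-(prop-2-en-1-yloxy)phenyl]acetate
Conditions: allyl bromide, K2CO3, acetone, 56 °C
Reagents that add atoms: allyl bromide, C=CCBr
Why: Williamson etherification of the phenoxide, under conditions (K2CO3 in acetone) too weakly basic to enolise the arylacetate.

Step 5
Reactants: 7 methyl 2,4-dihydroxybenzoate
Product: 8 methyl 2-hydroxy-4-(prop-2-en-1-yloxy)benzoate
Conditions: allyl bromide (1.05 equiv), K2CO3, acetone, 56 °C
Reagents that add atoms: allyl bromide, C=CCBr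
Why: Williamson etherification should occur at the 4-OH, because the 2-OH is hydrogen-bonded to the ester carbonyl and is the less nucleophilic phenol.

Step 6
Reactants: 6 methyl 2-[2-bromo-5-(3-methylbut-2-en-1-yl)-4-(prop-2-en-1-yloxy)phenyl]acetate, 8 methyl 2-hydroxy-4-(prop-2-en-1-yloxy)benzoate
Product: 10 methyl 2-(3-methylbut-2-en-1-yl)-10-oxo-3,7-bis(prop-2-en-1-yloxy)-10,11-dihydrodibenzo[b,f]oxepine-11-carboxylate (racemic at C-11 and largely enolised), via diaryl ether diester 9 (not isolated)
Conditions: CuI (10 mol%), N,N-dimethylglycine hydrochloride (30 mol%), Cs2CO3 (2.5 equiv), 1,4-dioxane, 90 °C; then KOt-Bu (1.5 equiv), THF, 0 to 25 °C, same flask; aq. HCl work-up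
Reagents that add atoms: none
Why: Cs2CO3 forms the phenoxide of 8, which deactivates its own benzoate toward intermolecular Claisen attack, so the first productive event is the copper-catalysed Ullmann etherification at the C–Br carbon of 6 (oxidative addition to a monovalent copper phenoxide, then C–O reductive elimination), giving diaryl ether 9; KOt-Bu then forms the arylacetate enolate, which adds to the benzoate carbonyl and expels methoxide (Dieckmann condensation), the product being held as its stabilised enolate, whose enol form already contains the C-10=C-11 double bond. The closest known reaction types are the Ullmann diaryl ether synthesis and the Dieckmann cyclisation, which together amount to a (4+3) annulation of a salicylate (O, two ring-B carbons, the ester carbon) with an ortho-bromo arylacetate (the C–Br carbon, its neighbour, the CH2). The oxepine ring closes in the second event by 7-exo-trig attack of the enolate carbon on the ester C=O. No lasting stereocentre is formed, since C-11 is enolisable and becomes sp2 later. The step needs O-arylation to come before C–C bond formation, because a C-10 ketone enolate formed first would close a benzofuran by O-arylation; adding the strong base only after the coupling secures this, and the regiochemistry is fixed because 6 has one halogen, 8 has one free phenol, and only the arylacetate has α-hydrogens.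

Step 7
Reactants: 10 methyl 2-(3-methylbut-2-en-1-yl)-10-oxo-3,7-bis(prop-2-en-1-yloxy)-10,11-dihydrodibenzo[b,f]oxepine-11-carboxylate
Product: 11 2-(3-methylbut-2-en-1-yl)-3,7-bis(prop-2-en-1-yloxy)dibenzo[b,f]oxepin-10(11H)-one
Conditions: LiCl, H2O, DMSO, 130 °C
Reagents that add atoms: none
Why: Krapcho dealkoxycarbonylation removes the activating ester under neutral conditions that should leave the allyl ethers and the prenyl group untouched.

Step 8
Reactants: 12 ethyl 3-methylbut-2-enoate
Product: 13 1-ethoxy-3-methyl-1-(trimethylsilyloxy)buta-1,3-diene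
Conditions: LiN(i-Pr)2, THF, −78 °C; then Me3SiCl
Reagents that add atoms: chlorotrimethylsilane, C[Si](C)(C)Cl
Why: γ-Deprotonation of the unsaturated ester and O-silylation give the silyl dienolate (silyl ketene acetal formation).

Step 9
Reactants: 13 1-ethoxy-3-methyl-1-(trimethylsilyloxy)buta-1,3-diene, 14 3-methylbut-2-enal
Product: 16 (6R)-4-methyl-6-(2-methylprop-1-en-1-yl)-5,6-dihydro-2H-pyran-2-one, via silyl aldolate 15 (not isolated)
Conditions: Cu(OTf)2 (10 mol%), Tol-BINAP (11 mol%; the antipode that gives 6R), Bu4N[Ph3SiF2] (20 mol%), THF, 25 °C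
Reagents that add atoms: none
Why: Catalytic asymmetric vinylogous Mukaiyama aldol reaction, in which the chiral copper dienolate adds through its γ-carbon, the (Z)-enoate aldolate lactonises, and the ligand sets C-5′ as (R).

Step 10
Reactants: 16 (6R)-4-methyl-6-(2-methylprop-1-en-1-yl)-5,6-dihydro-2H-pyran-2-one
Product: 17 (2Z,5R)-3,7-dimethylocta-2,6-diene-1,5-diol
Conditions: i-Bu2AlH (3.5 equiv), CH2Cl2, −78 to 0 °C; Rochelle salt work-up
Reagents that add atoms: none
Why: Hydride reduction of the unsaturated lactone through the lactol gives the diol by 1,2-reduction, the ring having fixed the (Z) geometry of the new allylic alcohol.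

Step 11
Reactants: 17 (2Z,5R)-3,7-dimethylocta-2,6-diene-1,5-diol
Product: 18 (2R)-1-[(2S,3R)-3-(hydroxymethyl)-2-methyloxiran-2-yl]-4-methylpent-3-en-2-ol
Conditions: Ti(Oi-Pr)4 (1 equiv), diethyl tartrate (its enantiomer chosen for the (2′R,3′S) epoxide), t-BuOOH (1.1 equiv), 4 Å molecular sieves, CH2Cl2, −25 °C
Reagents that add atoms: tert-butyl hydroperoxide, CC(C)(C)OO
Why: Sharpless asymmetric epoxidation of the primary (Z)-allylic alcohol with the chosen tartrate should give the (2′R,3′S) epoxide, while the (5′R) allylic alcohol should react more slowly because it is secondary and also bears a cis methyl group, so its alkene is left.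

Step 12
Reactants: 18 (2R)-1-[(2S,3R)-3-(hydroxymethyl)-2-methyloxiran-2-yl]-4-methylpent-3-en-2-ol
Product: 19 (1R)-1-[(2S)-3,3-dimethyloxiran-2-yl]-2-[(2S,3R)-3-(hydroxymethyl)-2-methyloxiran-2-yl]ethan-1-ol
Conditions: mCPBA, NaHCO3, CH2Cl2, 0 °C
Reagents that add atoms: 3-chloroperoxybenzoic acid, OOC(=O)c1cccc(Cl)c1
Why: Hydroxyl-directed peracid epoxidation, in which the C-5′–H eclipses the alkene to avoid allylic 1,3-strain with the cis methyl group and the hydrogen-bonded peracid attacks the face that gives the threo (5′R,6′S) epoxy alcohol.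

Step 13
Reactants: 19 (1R)-1-[(2S)-3,3-dimethyloxiran-2-yl]-2-[(2S,3R)-3-(hydroxymethyl)-2-methyloxiran-2-yl]ethan-1-ol
Product: 20 (1R)-1-[(2S)-3,3-dimethyloxiran-2-yl]-2-[(2S,3S)-3-(iodomethyl)-2-methyloxiran-2-yl]ethan-1-ol
Conditions: I2, PPh3, imidazole, THF, 0 °C
Reagents that add atoms: iodine, II
Why: Appel-type iodination should convert the primary alcohol faster than the hindered secondary one, with imidazole keeping the medium non-acidic for the epoxides.

Step 14
Reactants: 11 2-(3-methylbut-2-en-1-yl)-3,7-bis(prop-2-en-1-yloxy)dibenzo[b,f]oxepin-10(11H)-one, 20 (1R)-1-[(2S)-3,3-dimethyloxiran-2-yl]-2-[(2S,3S)-3-(iodomethyl)-2-methyloxiran-2-yl]ethan-1-ol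
Product: 21 11-{[(2R,3S)-3-{(2R)-2-[(2S)-3,3-dimethyloxiran-2-yl]-2-hydroxyethyl}-3-methyloxiran-2-yl]methyl}-2-(3-methylbut-2-en-1-yl)-3,7-bis(prop-2-en-1-yloxy)dibenzo[b,f]oxepin-10(11H)-one (both C-11 epimers)
Conditions: Cs2CO3 (1.2 equiv), DMF, 0 to 25 °C
Reagents that add atoms: none
Why: SN2 C-alkylation of the soft, aryl-conjugated enolate of 11 by the primary epoxy-carbinyl iodide, with a base too weak to ionise the secondary hydroxyl and trisubstituted epoxides too hindered to compete.

Step 15
Reactants: 21 the C-11-alkylated bis-epoxy ketone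
Product: 23 pentacyclic diol (4H-pyran and tetrahydropyran closed; (5′R)-OH and C-7′ tertiary OH free; both phenols as allyl ethers; 2′R,3′R,5′R,6′R), via pyranol epoxide 22 (not isolated)
Conditions: (+)-camphor-10-sulfonic acid (10 mol%), 4 Å molecular sieves, CH2Cl2, 0 to 25 °C
Reagents that add atoms: none
Why: Acid-triggered epoxide-opening cascade in which the C-10 carbonyl oxygen opens the 2′,3′-epoxide at its tertiary carbon C-3′ with inversion (6-endo) and loss of H-11 gives the enol ether, after which the freed C-2′ hydroxyl opens the 6′,7′-epoxide at C-6′ with inversion (6-exo), so C-2′ is retained and C-3′ and C-6′ follow from the epoxide configurations.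

Step 16
Reactants: 23 pentacyclic diol
Product: 25 3,7-di-O-allyl ether of the target (oxetane closed, 5′S), via mesylate 24 (not isolated)
Conditions: MsCl, Et3N, CH2Cl2, 0 °C; solvent exchange; KOt-Bu, THF, 0 to 25 °C
Reagents that add atoms: methanesulfonyl chloride, CS(=O)(=O)Cl (its atoms stay in 24 only)
Why: Mesylation of the only secondary hydroxyl, then intramolecular Williamson etherification (4-exo-tet) by the tertiary alkoxide with inversion at C-5′, should give the cis-fused oxetane.

Step 17
Reactants: 25 3,7-di-O-allyl ether of the target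
Product: 26 the target, CNP0102779.1
Conditions: Pd(PPh3)4 (5 mol%), morpholine (10 equiv), THF, 25 °C
Reagents that add atoms: none
Why: Palladium-catalysed allyl transfer to morpholine (Tsuji–Trost deallylation) should free both phenols under neutral conditions that spare the enol ether, the oxetane and the prenyl group.

**Compound list**

1 | 2-(2-bromo-4-methoxyphenyl)acetic acid | COc1ccc(CC(=O)O)c(Br)c1 | starting material
2 | 2-(2-bromo-4-hydroxyphenyl)acetic acid (not isolated) | OC(=O)Cc1ccc(O)cc1Br | intermediate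
3 | methyl 2-(2-bromo-4-hydroxyphenyl)acetate | COC(=O)Cc1ccc(O)cc1Br | intermediate
4 | methyl 2-(2-bromo-4-hydroxy-5-iodophenyl)acetate | COC(=O)Cc1cc(I)c(O)cc1Br | intermediate
5 | methyl 2-[2-bromo-4-hydroxy-5-(3-methylbut-2-en-1-yl)phenyl]acetate | COC(=O)Cc1cc(CC=C(C)C)c(O)cc1Br | intermediate
6 | methyl 2-[2-bromo-5-(3-methylbut-2-en-1-yl)-4-(prop-2-en-1-yloxy)phenyl]acetate | COC(=O)Cc1cc(CC=C(C)C)c(OCC=C)cc1Br | intermediate
7 | methyl 2,4-dihydroxybenzoate | COC(=O)c1ccc(O)cc1O | starting material
8 | methyl 2-hydroxy-4-(prop-2-en-1-yloxy)benzoate | COC(=O)c1ccc(OCC=C)cc1O | intermediate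
9 | methyl 2-[2-(2-methoxy-2-oxoethyl)-4-(3-methylbut-2-en-1-yl)-5-(prop-2-en-1-yloxy)phenoxy]-4-(prop-2-en-1-yloxy)benzoate (not isolated) | COC(=O)Cc1cc(CC=C(C)C)c(OCC=C)cc1Oc1cc(OCC=C)ccc1C(=O)OC | intermediate
10 | methyl 2-(3-methylbut-2-en-1-yl)-10-oxo-3,7-bis(prop-2-en-1-yloxy)-10,11-dihydrodibenzo[b,f]oxepine-11-carboxylate | COC(=O)C1C(=O)c2ccc(OCC=C)cc2Oc2cc(OCC=C)c(CC=C(C)C)cc21 | intermediate
11 | 2-(3-methylbut-2-en-1-yl)-3,7-bis(prop-2-en-1-yloxy)dibenzo[b,f]oxepin-10(11H)-one | O=C1Cc2cc(CC=C(C)C)c(OCC=C)cc2Oc2cc(OCC=C)ccc21 | intermediate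
12 | ethyl 3-methylbut-2-enoate | CCOC(=O)C=C(C)C | starting material
13 | 1-ethoxy-3-methyl-1-(trimethylsilyloxy)buta-1,3-diene | CCOC(=CC(C)=C)O[Si](C)(C)C | intermediate
14 | 3-methylbut-2-enal | CC(C)=CC=O | starting material
15 | ethyl (2Z,5R)-3,7-dimethyl-5-(trimethylsilyloxy)octa-2,6-dienoate (not isolated) | CCOC(=O)/C=C(C)\C[C@@H](O[Si](C)(C)C)C=C(C)C | intermediate
16 | (6R)-4-methyl-6-(2-methylprop-1-en-1-yl)-5,6-dihydro-2H-pyran-2-one | O=C1C=C(C)C[C@H](C=C(C)C)O1 | intermediate
17 | (2Z,5R)-3,7-dimethylocta-2,6-diene-1,5-diol | OC/C=C(C)\C[C@@H](O)C=C(C)C | intermediate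
18 | (2R)-1-[(2S,3R)-3-(hydroxymethyl)-2-methyloxiran-2-yl]-4-methylpent-3-en-2-ol | OC[C@H]1O[C@@]1(C)C[C@@H](O)C=C(C)C | intermediate
19 | (1R)-1-[(2S)-3,3-dimethyloxiran-2-yl]-2-[(2S,3R)-3-(hydroxymethyl)-2-methyloxiran-2-yl]ethan-1-ol | OC[C@H]1O[C@@]1(C)C[C@@H](O)[C@@H]1OC1(C)C | intermediate
20 | (1R)-1-[(2S)-3,3-dimethyloxiran-2-yl]-2-[(2S,3S)-3-(iodomethyl)-2-methyloxiran-2-yl]ethan-1-ol | IC[C@H]1O[C@@]1(C)C[C@@H](O)[C@@H]1OC1(C)C | intermediate
21 | 11-{[(2R,3S)-3-{(2R)-2-[(2S)-3,3-dimethyloxiran-2-yl]-2-hydroxyethyl}-3-methyloxiran-2-yl]methyl}-2-(3-methylbut-2-en-1-yl)-3,7-bis(prop-2-en-1-yloxy)dibenzo[b,f]oxepin-10(11H)-one | O=C1C(C[C@H]2O[C@@]2(C)C[C@@H](O)[C@@H]2OC2(C)C)c2cc(CC=C(C)C)c(OCC=C)cc2Oc2cc(OCC=C)ccc21 | intermediate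
22 | pyranol epoxide: 4H-pyran closed between the C-10 oxygen and C-3′ (3′R), free (2′R)-OH, (5′R)-OH and (6′S)-6′,7′-epoxide unchanged (not isolated) | CC(C)=CCc1cc2c(cc1OCC=C)Oc1cc(OCC=C)ccc1C1=C2C[C@@H](O)[C@@](C)(C[C@@H](O)[C@@H]2OC2(C)C)O1 | intermediate
23 | pentacyclic diol: tetrahydropyran also closed (O–C-6′, 6′R), (5′R)-OH and 2-hydroxypropan-2-yl on C-6′, phenols as allyl ethers | CC(C)=CCc1cc2c(cc1OCC=C)Oc1cc(OCC=C)ccc1C1=C2C[C@H]2O[C@@H](C(C)(C)O)[C@H](O)C[C@@]2(C)O1 | intermediate
24 | 5′-O-methanesulfonate of 23 (not isolated) | CC(C)=CCc1cc2c(cc1OCC=C)Oc1cc(OCC=C)ccc1C1=C2C[C@H]2O[C@@H](C(C)(C)O)[C@H](OS(C)(=O)=O)C[C@@]2(C)O1 | intermediate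
25 | 3,7-di-O-allyl ether of the target | CC(C)=CCc1cc2c(cc1OCC=C)Oc1cc(OCC=C)ccc1C1=C2C[C@H]2O[C@@H]3[C@H](C[C@@]2(C)O1)OC3(C)C | intermediate
26 | CNP0102779.1: 3,7-dihydroxy-2-prenyldibenzo[b,f]oxepine with the C-10/C-11 enol ether fused to the (2′R,3′R,5′S,6′R) pyran–tetrahydropyran–oxetane unit | CC(C)=CCc1cc2c(cc1O)Oc1cc(O)ccc1C1=C2C[C@H]2O[C@@H]3[C@H](C[C@@]2(C)O1)OC3(C)C | target

**Step count and risks**

Total step count: 17.
Longest linear sequence: 10 steps (1, 2, 3, 4, 6, 7, 14, 15, 16, 17); the side-chain arm (8 to 13, then 14 to 17) is equally long.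

Steps most likely to fail:

Step 15. What may go wrong: the second epoxide may open at its tertiary carbon (seven-membered endo closure) instead of at C-6′, and the first opening may lose inversion at C-3′ through an open tertiary cation. Fallback, setting out from 20 and 11 and coming back at 23: the secondary hydroxyl of 20 is silylated (t-BuMe2SiCl, imidazole, DMF) to the silyl ether of the bis-epoxy iodide F3. Ketone 11 is alkylated with it (Cs2CO3, DMF) to the silylated bis-epoxy ketone F4. Pyridinium p-toluenesulfonate in CH2Cl2 closes only the pyran ring, since the remaining epoxide is deactivated by the neighbouring silyloxy group, giving the silylated pyranol epoxide F5. NaH in THF/DMSO then closes the tetrahydropyran by alkoxide attack at the secondary carbon C-6′ (6-exo, no acid, so no tertiary-cation bias), giving the silylated tertiary alcohol F6. Bu4NF in THF removes the silyl group and returns diol 23.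

Step 16. What may go wrong: Grob fragmentation of the tertiary alkoxide (loss of acetone, with a ring enol ether forming) may compete with four-membered ring closure. Fallback, setting out from 23 and coming back at 25: the ring is closed without any alkoxide. The secondary hydroxyl is converted at −78 °C (Tf2O, 2,6-lutidine, CH2Cl2) into the 5′-O-trifluoromethanesulfonate of 23 F7, and on warming the neutral tertiary hydroxyl displaces the triflate with inversion, so the electron push that fragmentation needs is absent.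

Step 6. What may go wrong: C–O coupling between a chelating, hydrogen-bonded salicylate phenoxide and an ortho-substituted bromoarene may be slow, with ester cleavage and isomerisation of the allyl ethers by the strong base. Fallback, setting out from 6 and coming back at 11: the ring is closed at the other side of the ketone. Bromide 6 is coupled (CuI, N,N-dimethylglycine, Cs2CO3, dioxane, 90 °C) with bought, unhindered 3-(prop-2-en-1-yloxy)phenol to give methyl 2-[5-(3-methylbut-2-en-1-yl)-4-(prop-2-en-1-yloxy)-2-[3-(prop-2-en-1-yloxy)phenoxy]phenyl]acetate F1. LiOH in THF/H2O gives 2-[5-(3-methylbut-2-en-1-yl)-4-(prop-2-en-1-yloxy)-2-[3-(prop-2-en-1-yloxy)phenoxy]phenyl]acetic acid F2. Intramolecular Friedel–Crafts acylation (trifluoroacetic anhydride, CH2Cl2, 0 °C) para to the allyloxy group and ortho to the diaryl ether oxygen then gives ketone 11 directly.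

**Further compounds**

F1 | step 6 | methyl 2-[5-(3-methylbut-2-en-1-yl)-4-(prop-2-en-1-yloxy)-2-[3-(prop-2-en-1-yloxy)phenoxy]phenyl]acetate | COC(=O)Cc1cc(CC=C(C)C)c(OCC=C)cc1Oc1cccc(OCC=C)c1
F2 | step 6 | 2-[5-(3-methylbut-2-en-1-yl)-4-(prop-2-en-1-yloxy)-2-[3-(prop-2-en-1-yloxy)phenoxy]phenyl]acetic acid | OC(=O)Cc1cc(CC=C(C)C)c(OCC=C)cc1Oc1cccc(OCC=C)c1
F3 | step 15 | tert-butyldimethylsilyl ether of 20 | IC[C@H]1O[C@@]1(C)C[C@@H](O[Si](C)(C)C(C)(C)C)[C@@H]1OC1(C)C
F4 | step 15 | 5′-O-tert-butyldimethylsilyl ether of 21 | O=C1C(C[C@H]2O[C@@]2(C)C[C@@H](O[Si](C)(C)C(C)(C)C)[C@@H]2OC2(C)C)c2cc(CC=C(C)C)c(OCC=C)cc2Oc2cc(OCC=C)ccc21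
F5 | step 15 | 5′-O-tert-butyldimethylsilyl ether of 22 | CC(C)=CCc1cc2c(cc1OCC=C)Oc1cc(OCC=C)ccc1C1=C2C[C@@H](O)[C@@](C)(C[C@@H](O[Si](C)(C)C(C)(C)C)[C@@H]2OC2(C)C)O1
F6 | step 15 | 5′-O-tert-butyldimethylsilyl ether of 23 | CC(C)=CCc1cc2c(cc1OCC=C)Oc1cc(OCC=C)ccc1C1=C2C[C@H]2O[C@@H](C(C)(C)O)[C@H](O[Si](C)(C)C(C)(C)C)C[C@@]2(C)O1
F7 | step 16 | 5′-O-trifluoromethanesulfonate of 23 | CC(C)=CCc1cc2c(cc1OCC=C)Oc1cc(OCC=C)ccc1C1=C2C[C@H]2O[C@@H](C(C)(C)O)[C@H](OS(=O)(=O)C(F)(F)F)C[C@@]2(C)O1
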